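Dimethyl squarate supplies C5–C8 of the arene, whose six substituents are five contiguous oxygens (O1 on C8a, OMe on C8, C7 and C6, free OH on C5) and one carbon (C4 on C4a).
C8a and C4a are C6 and C5, the enol-ether C=C, of a 6-lithiated 2,2-disubstituted 3,4-dihydro-2H-pyran; thermal ring expansion of the resulting 4-pyranyl-4-methoxycyclobutenone forms the C4a–C5 bond and the benzene ring, and C3=C4 is introduced last by dehydrogenation.
The dihydropyran comes from an (R)-configured tertiary homoallylic alcohol (hydroformylation to the lactol, dehydration), and the alcohol from catalytic asymmetric allylboration of a methyl ketone.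
The ketone comes from the endo Diels–Alder adduct of acrolein and (E)-3-methylpenta-1,3-diene: aza-enolate alkylation sets the quaternary centre and the formyl group is reduced to methyl.
Ring order: cyclohexene, then dihydropyran, then benzene ring, then chroman to 2H-chromene.

Key step: step 12

Assumption: the absolute sense of catalyst-controlled step 1 is assigned by analogy with simpler substrates and is checked on the first run, the mirror-image catalyst being used if the opposite sense is found; in step 8 the catalyst enantiomer that leads to the drawn configuration is assigned by a check on the first run; of diene 2 only the E isomer takes part in the cycloaddition.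

Step 1
Reactants: 1 acrolein; 2 (E)-3-methylpenta-1,3-diene
Product: 3 (1S,2S)-2,3-dimethylcyclohex-3-ene-1-carbaldehyde (formyl cis to the C2 methyl)
Conditions: cationic oxazaborolidine from (S)-α,α-diphenylprolinol, o-tolylboronic acid and Tf2NH (20 mol%), CH2Cl2, −78 °C
Reagents that add atoms: none
Why: Lewis-acid-catalysed asymmetric Diels–Alder reaction in which the boron-bound enal should bond its formyl-bearing carbon to the methyl-bearing diene terminus (the 1-methyl "ortho" effect is expected to outweigh the opposing 2-methyl effect), endo addition to the E-diene gives the 1,2-cis adduct, and the catalyst shields one enal face so that C2 is set as S; C1 is erased in step 4, so exo adduct would lower the ee and must be kept small.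

Step 2
Reactants: 3 (1S,2S)-2,3-dimethylcyclohex-3-ene-1-carbaldehyde
Product: 4 (E)-N-tert-butyl-1-[(1S,2S)-2,3-dimethylcyclohex-3-en-1-yl]methanimine
Conditions: t-BuNH2, MgSO4, Et2O, 0 °C → rt
Reagents that add atoms: tert-butylamine, CC(C)(C)N
Why: Imine condensation driven by the drying agent; the bulky N-substituent later blocks addition of the amide base to C=N, and any epimerisation at C1 is of no consequence.

Step 3
Reactants: 5 2-(2-bromoethyl)-2-methyl-1,3-dioxolane
Product: 6 2-(2-iodoethyl)-2-methyl-1,3-dioxolane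
Conditions: NaI, NaHCO3 (cat.), acetone, reflux
Reagents that add atoms: sodium iodide, [Na+].[I-]
Why: Finkelstein halide exchange driven by precipitation of NaBr gives the more reactive primary iodide, with the ketal kept intact by the trace of base.

Step 4
Reactants: 4 (E)-N-tert-butyl-1-[(1S,2S)-2,3-dimethylcyclohex-3-en-1-yl]methanimine; 6 2-(2-iodoethyl)-2-methyl-1,3-dioxolane
Product: 9 (1R,2R)-2,3-dimethyl-1-[2-(2-methyl-1,3-dioxolan-2-yl)ethyl]cyclohex-3-ene-1-carbaldehyde (formyl cis to the C2 methyl; side chain trans), via lithium aza-enolate 7 (not isolated), via alkylated tert-butylimine 8 (not isolated)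
Conditions: LiN(iPr)2, THF, 0 °C; 6, DMPU, −78 °C → rt; then AcOH/NaOAc/H2O (pH 4.5), rt
Reagents that add atoms: water, O
Why: Metalloenamine (aza-enolate) alkylation in which the C2 methyl lies pseudoaxial to avoid allylic strain with the ring C3 methyl and the exocyclic C=C–N unit, so the primary iodide should attack C1 from the opposite face and place the chain trans to that methyl; buffered hydrolysis then frees the non-enolisable aldehyde while the dioxolane survives.

Step 5
Reactants: 9 (1R,2R)-2,3-dimethyl-1-[2-(2-methyl-1,3-dioxolan-2-yl)ethyl]cyclohex-3-ene-1-carbaldehyde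
Product: 11 2-methyl-2-{2-[(1S,2S)-1,2,3-trimethylcyclohex-3-en-1-yl]ethyl}-1,3-dioxolane, via hydrazone 10 (not isolated)
Conditions: N2H4·H2O, KOH, diethylene glycol, 130 °C then 200 °C
Reagents that add atoms: none
Why: Wolff–Kishner reduction (Huang-Minlon procedure) converts the hindered formyl group into the C1 methyl by loss of N2 from the hydrazone anion; the dioxolane, the isolated trisubstituted alkene and both ring stereocentres are stable to hot base.

Step 6
Reactants: 11 2-methyl-2-{2-[(1S,2S)-1,2,3-trimethylcyclohex-3-en-1-yl]ethyl}-1,3-dioxolane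
Product: 12 4-[(1S,2S)-1,2,3-trimethylcyclohex-3-en-1-yl]butan-2-one
Conditions: PPTS, acetone/H2O, 50 °C
Reagents that add atoms: water, O
Why: Mild acid-catalysed ketal hydrolysis releases the methyl ketone under conditions too weak to move the trisubstituted ring alkene.

Step 7
Reactants: 13 triisopropyl borate; 14 allylmagnesium bromide
Product: 16 allyldiisopropoxyborane, via bromomagnesium allyltriisopropoxyborate 15 (not isolated)
Conditions: Et2O, −78 °C → rt; HCl (in Et2O), 0 °C; distil
Reagents that add atoms: none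
Why: Grignard addition to the borate gives the ate complex, which anhydrous HCl collapses to the acyclic allylboronate; an acyclic ester is chosen because a pinacol ester would not exchange with the diol catalyst of step 8.

Step 8
Reactants: 12 4-[(1S,2S)-1,2,3-trimethylcyclohex-3-en-1-yl]butan-2-one; 16 allyldiisopropoxyborane
Product: 18 (3R)-3-methyl-1-[(1S,2S)-1,2,3-trimethylcyclohex-3-en-1-yl]hex-5-en-3-ol, via diisopropyl borate ester 17 (not isolated)
Conditions: 3,3'-dibromo-1,1'-bi-2-naphthol (15 mol%, the enantiomer that gives the 3R alcohol), PhCF3/PhCH3 (3:1), −35 °C; aq. NaHCO3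
Reagents that add atoms: none
Why: Chiral-diol-catalysed asymmetric allylboration of a ketone, in which exchange of one isopropoxy group for the binaphthol gives a more Lewis-acidic boronate that transfers allyl through a closed chair transition state to one face of the methyl ketone, setting the (R)-carbinol by catalyst control with no influence expected from the remote ring centres.

Step 9
Reactants: 18 (3R)-3-methyl-1-[(1S,2S)-1,2,3-trimethylcyclohex-3-en-1-yl]hex-5-en-3-ol
Product: 20 (6S)-6-methyl-6-{2-[(1S,2S)-1,2,3-trimethylcyclohex-3-en-1-yl]ethyl}tetrahydro-2H-pyran-2-ol (anomer mixture), via open-chain hydroxy aldehyde 19 (not isolated)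
Conditions: Rh(acac)(CO)2 (1 mol%), Xantphos (2 mol%), CO/H2 (1:1, 10 bar), toluene, 70 °C
Reagents that add atoms: carbon monoxide, [C-]#[O+]
Why: Linear-selective rhodium hydroformylation with a wide-bite-angle diphosphine formylates only the monosubstituted alkene (the trisubstituted ring alkene is inert), and the δ-hydroxy aldehyde closes spontaneously to the six-membered lactol.

Step 10
Reactants: 20 (6S)-6-methyl-6-{2-[(1S,2S)-1,2,3-trimethylcyclohex-3-en-1-yl]ethyl}tetrahydro-2H-pyran-2-ol
Product: 22 (2S)-2-methyl-2-{2-[(1S,2S)-1,2,3-trimethylcyclohex-3-en-1-yl]ethyl}-3,4-dihydro-2H-pyran, via anomeric mesylate 21 (not isolated)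
Conditions: MsCl, Et3N, THF, 0 °C → 65 °C
Reagents that add atoms: none
Why: Lactol dehydration by mesylation of the anomeric hydroxyl and amine-induced elimination gives the cyclic enol ether without touching the quaternary carbinol carbon (the descriptor stays S).

Step 11
Reactants: 22 (2S)-2-methyl-2-{2-[(1S,2S)-1,2,3-trimethylcyclohex-3-en-1-yl]ethyl}-3,4-dihydro-2H-pyran; 23 dimethyl squarate
Product: 26 2,3,4-trimethoxy-4-[(6S)-6-methyl-6-{2-[(1S,2S)-1,2,3-trimethylcyclohex-3-en-1-yl]ethyl}-5,6-dihydro-4H-pyran-2-yl]cyclobut-2-en-1-one (both epimers at the cyclobutenone C4), via 6-lithiodihydropyran 24 (not isolated), via lithium alkoxide adduct 25 (not isolated)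
Conditions: t-BuLi, THF/pentane, −78 → 0 °C; add to 23, THF, −78 °C; MeOTf, −78 → 0 °C
Reagents that add atoms: methyl triflate, COS(=O)(=O)C(F)(F)F
Why: α-Lithiation of the enol ether at the vinylic C6–H, 1,2-addition of the vinyllithium to one squarate carbonyl at low temperature and O-methylation of the tertiary lithium alkoxide give the 4-alkenyl-4-methoxycyclobutenone; the new cyclobutenone centre is uncontrolled and vanishes in step 12.

Step 12
Reactants: 26 2,3,4-trimethoxy-4-[(6S)-6-methyl-6-{2-[(1S,2S)-1,2,3-trimethylcyclohex-3-en-1-yl]ethyl}-5,6-dihydro-4H-pyran-2-yl]cyclobut-2-en-1-one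
Product: 29 (2R)-6,7,8-trimethoxy-2-methyl-2-{2-[(1S,2S)-1,2,3-trimethylcyclohex-3-en-1-yl]ethyl}-3,4-dihydro-2H-chromen-5-ol, via dienylketene 27 (not isolated), via cyclohexadienone 28 (not isolated)
Conditions: degassed toluene, 110 °C
Reagents that add atoms: none
Why: Heating opens the cyclobutenone by conrotatory 4π electrocyclic cleavage of the C1–C4 bond to dienylketene 27, the donor 4-methoxy group rotating outward so that the pyranyl C=C is held cis to the ketene. A thermal 6π electrocyclisation then bonds the ketene carbon to C5 of the pyran (the C4a–C5 bond), closing the six-membered carbocycle onto the existing pyran as dienone 28, which enolises to the phenol. The closest known reaction type is the thermal ring expansion of 4-alkenyl-4-alkoxycyclobutenones derived from squarate esters to polyoxygenated phenols and hydroquinone monoethers. No stereocentre is created, because C4a of 28 becomes aromatic and both epimers of 26 converge, while C2 and the ring centres are not involved. The step needs inward rotation of the pyranyl group, which the outward preference of the 4-methoxy group secures, and the symmetry of the squarate removes any regiochemical choice: the ketene oxygen becomes the free C5–OH and the oxygen methylated in step 11 becomes the C8–OMe next to O1.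

Step 13
Reactants: 29 (2R)-6,7,8-trimethoxy-2-methyl-2-{2-[(1S,2S)-1,2,3-trimethylcyclohex-3-en-1-yl]ethyl}-3,4-dihydro-2H-chromen-5-ol
Product: 30 (2R)-6,7,8-trimethoxy-2-methyl-2-{2-[(1S,2S)-1,2,3-trimethylcyclohex-3-en-1-yl]ethyl}-3,4-dihydro-2H-chromen-5-yl acetate
Conditions: Ac2O, pyridine, DMAP (cat.), CH2Cl2, rt
Reagents that add atoms: acetic anhydride, CC(=O)OC(C)=O
Why: Nucleophile-catalysed acylation masks the oxidation-prone para-alkoxyphenol before the quinone oxidant is used.

Step 14
Reactants: 30 (2R)-6,7,8-trimethoxy-2-methyl-2-{2-[(1S,2S)-1,2,3-trimethylcyclohex-3-en-1-yl]ethyl}-3,4-dihydro-2H-chromen-5-yl acetate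
Product: 31 (2R)-6,7,8-trimethoxy-2-methyl-2-{2-[(1S,2S)-1,2,3-trimethylcyclohex-3-en-1-yl]ethyl}-2H-chromen-5-yl acetate
Conditions: DDQ (1.5 equiv), benzene, 80 °C
Reagents that add atoms: none
Why: DDQ dehydrogenation of a chroman to a 2H-chromene, in which hydride abstraction from benzylic C4 gives a cation stabilised by O1 (ortho) and the C7 methoxy (para) and loss of a C3 proton gives the C3=C4 bond; the acetate prevents quinone formation, the isolated ring alkene is a much poorer hydride donor, and the quaternary C2 cannot epimerise.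

Step 15
Reactants: 31 (2R)-6,7,8-trimethoxy-2-methyl-2-{2-[(1S,2S)-1,2,3-trimethylcyclohex-3-en-1-yl]ethyl}-2H-chromen-5-yl acetate
Product: 32 (2R)-6,7,8-trimethoxy-2-methyl-2-{2-[(1S,2S)-1,2,3-trimethylcyclohex-3-en-1-yl]ethyl}-2H-chromen-5-ol (target CNP0185215.2)
Conditions: K2CO3 (0.2 equiv), MeOH, rt, argon
Reagents that add atoms: none
Why: Base-catalysed transesterification (methanolysis) of the aryl acetate frees the C5 phenol, and nothing else in the molecule is base-labile.

Compound list
1 | acrolein | C=CC=O | starting material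
2 | (E)-3-methylpenta-1,3-diene | C=C/C(C)=C/C | starting material
3 | (1S,2S)-2,3-dimethylcyclohex-3-ene-1-carbaldehyde | O=C[C@H]1CCC=C(C)[C@H]1C | intermediate
4 | (E)-N-tert-butyl-1-[(1S,2S)-2,3-dimethylcyclohex-3-en-1-yl]methanimine | CC(C)(C)/N=C/[C@H]1CCC=C(C)[C@H]1C | intermediate
5 | 2-(2-bromoethyl)-2-methyl-1,3-dioxolane | CC1(CCBr)OCCO1 | starting material
6 | 2-(2-iodoethyl)-2-methyl-1,3-dioxolane | CC1(CCI)OCCO1 | intermediate
7 | lithium aza-enolate of 4 (N-lithio enamide, exocyclic C=C, C2 centre intact) | [Li]N(C=C1CCC=C(C)[C@H]1C)C(C)(C)C | intermediate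
8 | N-tert-butyl imine of aldehyde 9 | CC1(CC[C@]2(/C=N/C(C)(C)C)CCC=C(C)[C@H]2C)OCCO1 | intermediate
9 | (1R,2R)-2,3-dimethyl-1-[2-(2-methyl-1,3-dioxolan-2-yl)ethyl]cyclohex-3-ene-1-carbaldehyde | CC1(CC[C@]2(C=O)CCC=C(C)[C@H]2C)OCCO1 | intermediate
10 | hydrazone of aldehyde 9 | CC1(CC[C@]2(/C=N/N)CCC=C(C)[C@H]2C)OCCO1 | intermediate
11 | 2-methyl-2-{2-[(1S,2S)-1,2,3-trimethylcyclohex-3-en-1-yl]ethyl}-1,3-dioxolane | CC1(CC[C@]2(C)CCC=C(C)[C@H]2C)OCCO1 | intermediate
12 | 4-[(1S,2S)-1,2,3-trimethylcyclohex-3-en-1-yl]butan-2-one | CC(=O)CC[C@]1(C)CCC=C(C)[C@H]1C | intermediate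
13 | triisopropyl borate | CC(C)OB(OC(C)C)OC(C)C | starting material
14 | allylmagnesium bromide | C=CC[Mg]Br | starting material
15 | bromomagnesium allyltriisopropoxyborate | C=CC[B-](OC(C)C)(OC(C)C)OC(C)C.[Mg+2].[Br-] | intermediate
16 | allyldiisopropoxyborane | C=CCB(OC(C)C)OC(C)C | intermediate
17 | diisopropyl borate ester of alcohol 18 | CC(C)OB(OC(C)C)O[C@](C)(CC[C@]1(C)CCC=C(C)[C@H]1C)CC=C | intermediate
18 | (3R)-3-methyl-1-[(1S,2S)-1,2,3-trimethylcyclohex-3-en-1-yl]hex-5-en-3-ol | O[C@](C)(CC[C@]1(C)CCC=C(C)[C@H]1C)CC=C | intermediate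
19 | (5S)-5-hydroxy-5-methyl-7-[(1S,2S)-1,2,3-trimethylcyclohex-3-en-1-yl]heptanal | O[C@](C)(CC[C@]1(C)CCC=C(C)[C@H]1C)CCCC=O | intermediate
20 | (6S)-6-methyl-6-{2-[(1S,2S)-1,2,3-trimethylcyclohex-3-en-1-yl]ethyl}tetrahydro-2H-pyran-2-ol (anomer mixture) | OC1CCC[C@@](C)(CC[C@]2(C)CCC=C(C)[C@H]2C)O1 | intermediate
21 | anomeric mesylate of lactol 20 | CS(=O)(=O)OC1CCC[C@@](C)(CC[C@]2(C)CCC=C(C)[C@H]2C)O1 | intermediate
22 | (2S)-2-methyl-2-{2-[(1S,2S)-1,2,3-trimethylcyclohex-3-en-1-yl]ethyl}-3,4-dihydro-2H-pyran | O1[C@](C)(CC[C@]2(C)CCC=C(C)[C@H]2C)CCC=C1 | intermediate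
23 | dimethyl squarate (3,4-dimethoxycyclobut-3-ene-1,2-dione) | COC1=C(OC)C(=O)C1=O | starting material
24 | 6-lithio derivative of dihydropyran 22 | [Li]C1=CCC[C@@](C)(CC[C@]2(C)CCC=C(C)[C@H]2C)O1 | intermediate
25 | lithium 2,3-dimethoxy-4-oxo-1-(dihydropyranyl)cyclobut-2-en-1-olate (adduct of 24 and 23) | [Li]OC1(C(OC)=C(OC)C1=O)C1=CCC[C@@](C)(CC[C@]2(C)CCC=C(C)[C@H]2C)O1 | intermediate
26 | 2,3,4-trimethoxy-4-[(6S)-6-methyl-6-{2-[(1S,2S)-1,2,3-trimethylcyclohex-3-en-1-yl]ethyl}-5,6-dihydro-4H-pyran-2-yl]cyclobut-2-en-1-one | COC1=C(OC)C(OC)(C1=O)C3=CCC[C@@](C)(CC[C@]2(C)CCC=C(C)[C@H]2C)O3 | intermediate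
27 | dienylketene from ring opening of 26 (pyranyl cis to the ketene) | O=C=C(OC)/C(OC)=C(OC)\C1=CCC[C@@](C)(CC[C@]2(C)CCC=C(C)[C@H]2C)O1 | intermediate
28 | 6,7,8-trimethoxy-2-methyl-2-{2-[(1S,2S)-1,2,3-trimethylcyclohex-3-en-1-yl]ethyl}-2,3,4,4a-tetrahydro-5H-chromen-5-one | COC1=C(OC)C(OC)=C2O[C@](C)(CC[C@]3(C)CCC=C(C)[C@H]3C)CCC2C1=O | intermediate
29 | (2R)-6,7,8-trimethoxy-2-methyl-2-{2-[(1S,2S)-1,2,3-trimethylcyclohex-3-en-1-yl]ethyl}-3,4-dihydro-2H-chromen-5-ol | COc1c(O)c2c(c(OC)c1OC)O[C@](C)(CC[C@]1(C)CCC=C(C)[C@H]1C)CC2 | intermediate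
30 | (2R)-6,7,8-trimethoxy-2-methyl-2-{2-[(1S,2S)-1,2,3-trimethylcyclohex-3-en-1-yl]ethyl}-3,4-dihydro-2H-chromen-5-yl acetate | COc1c(OC(C)=O)c2c(c(OC)c1OC)O[C@](C)(CC[C@]1(C)CCC=C(C)[C@H]1C)CC2 | intermediate
31 | (2R)-6,7,8-trimethoxy-2-methyl-2-{2-[(1S,2S)-1,2,3-trimethylcyclohex-3-en-1-yl]ethyl}-2H-chromen-5-yl acetate | COc1c(OC(C)=O)c2c(c(OC)c1OC)O[C@](C)(CC[C@]1(C)CCC=C(C)[C@H]1C)C=C2 | intermediate
32 | (2R)-6,7,8-trimethoxy-2-methyl-2-{2-[(1S,2S)-1,2,3-trimethylcyclohex-3-en-1-yl]ethyl}-2H-chromen-5-ol | COc1c(O)c2c(c(OC)c1OC)O[C@](C)(CC[C@]1(C)CCC=C(C)[C@H]1C)C=C2 | target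

Total step count: 15.
Longest linear sequence: 13 steps (1, 2, 4, 5, 6, 8, 9, 10, 11, 12, 13, 14, 15); steps 3 and 7 prepare side reagents.

Steps most likely to fail

1. Step 1. The two diene methyls direct in opposite senses, so some regioisomeric adduct may form, and exo addition or weak face shielding of the unsubstituted enal would lower the ee of the only centre that is kept. The fallback is auxiliary control, setting out from diene 2 and returning at 3. Diene 2 is added to commercial (R)-3-acryloyl-4-benzyloxazolidin-2-one with Et2AlCl in CH2Cl2 at −78 °C. The bidentate aluminium chelate is attacked on the face away from the benzyl group in the endo mode, which should give the crystalline (R)-4-benzyl-3-[(1S,2S)-2,3-dimethylcyclohex-3-ene-1-carbonyl]oxazolidin-2-one F1, and minor isomers are removed by recrystallisation. Reduction with LiBH4 (THF/MeOH, 0 °C) gives [(1S,2S)-2,3-dimethylcyclohex-3-en-1-yl]methanol F2 and returns the auxiliary. Dess–Martin oxidation (NaHCO3, CH2Cl2) then gives aldehyde 3.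

2. Step 4. The crowded aza-enolate may eliminate HI from the β-branched iodide, alkylate on nitrogen, or discriminate poorly between its two faces. The fallback uses a smaller and more nucleophilic metalated nitrile, setting out from 3 and returning at 9. Aldehyde 3 is converted with NH2OH·HCl and pyridine into 2,3-dimethylcyclohex-3-ene-1-carbaldehyde oxime F3. Dehydration with Ac2O at reflux gives (1S,2S)-2,3-dimethylcyclohex-3-ene-1-carbonitrile F4. Deprotonation with LiN(iPr)2 (THF, −78 °C) and alkylation with iodide 6, again anti to the pseudoaxial C2 methyl, should give 2,3-dimethyl-1-[2-(2-methyl-1,3-dioxolan-2-yl)ethyl]cyclohex-3-ene-1-carbonitrile (cyano cis to the C2 methyl) F5. Reduction with i-Bu2AlH (toluene, −78 °C) and buffered aqueous tartrate hydrolysis of the aluminium imine then give aldehyde 9.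

3. Step 8. The closed transition state may not distinguish the methyl from the primary-alkyl flank of the ketone well enough. The fallback sets the carbinol centre by Sharpless asymmetric epoxidation, setting out from 12 and returning at 18.
   - Horner–Wadsworth–Emmons olefination of 12 (triethyl phosphonoacetate, NaH, THF) gives ethyl (E)-3-methyl-5-[(1S,2S)-1,2,3-trimethylcyclohex-3-en-1-yl]pent-2-enoate F6, with the Z isomer removed by chromatography.
   - Reduction with i-Bu2AlH (CH2Cl2, −78 °C) gives (E)-3-methyl-5-[(1S,2S)-1,2,3-trimethylcyclohex-3-en-1-yl]pent-2-en-1-ol F7.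
   - Epoxidation with Ti(OiPr)4, D-(−)-diethyl tartrate and t-BuOOH (4 Å sieves, CH2Cl2, −20 °C) should give [(2R,3R)-3-methyl-3-{2-[(1S,2S)-1,2,3-trimethylcyclohex-3-en-1-yl]ethyl}oxiran-2-yl]methanol F8; the ring alkene has no directing hydroxyl and is left alone.
   - Hydroxyl-directed hydride opening at C2 with NaAlH2(OCH2CH2OCH3)2 (THF, 0 °C) gives (3R)-3-methyl-5-[(1S,2S)-1,2,3-trimethylcyclohex-3-en-1-yl]pentane-1,3-diol F9.
   - Selective oxidation of the primary alcohol (TEMPO, PhI(OAc)2, CH2Cl2) gives (3R)-3-hydroxy-3-methyl-5-[(1S,2S)-1,2,3-trimethylcyclohex-3-en-1-yl]pentanal F10.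
   - Wittig methylenation (Ph3PCH3Br, KOtBu, THF) then gives homoallylic alcohol 18.

Further compounds
F1 | step 1 | (R)-4-benzyl-3-[(1S,2S)-2,3-dimethylcyclohex-3-ene-1-carbonyl]oxazolidin-2-one | O=C([C@H]1CCC=C(C)[C@H]1C)N1[C@H](Cc2ccccc2)COC1=O
F2 | step 1 | [(1S,2S)-2,3-dimethylcyclohex-3-en-1-yl]methanol | OC[C@H]1CCC=C(C)[C@H]1C
F3 | step 4 | 2,3-dimethylcyclohex-3-ene-1-carbaldehyde oxime | ON=C[C@H]1CCC=C(C)[C@H]1C
F4 | step 4 | (1S,2S)-2,3-dimethylcyclohex-3-ene-1-carbonitrile | N#C[C@H]1CCC=C(C)[C@H]1C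
F5 | step 4 | 2,3-dimethyl-1-[2-(2-methyl-1,3-dioxolan-2-yl)ethyl]cyclohex-3-ene-1-carbonitrile (cyano cis to the C2 methyl) | CC1(CC[C@]2(C#N)CCC=C(C)[C@H]2C)OCCO1
F6 | step 8 | ethyl (E)-3-methyl-5-[(1S,2S)-1,2,3-trimethylcyclohex-3-en-1-yl]pent-2-enoate | CCOC(=O)/C=C(\C)CC[C@]1(C)CCC=C(C)[C@H]1C
F7 | step 8 | (E)-3-methyl-5-[(1S,2S)-1,2,3-trimethylcyclohex-3-en-1-yl]pent-2-en-1-ol | OC/C=C(\C)CC[C@]1(C)CCC=C(C)[C@H]1C
F8 | step 8 | [(2R,3R)-3-methyl-3-{2-[(1S,2S)-1,2,3-trimethylcyclohex-3-en-1-yl]ethyl}oxiran-2-yl]methanol | O1[C@](C)(CC[C@]2(C)CCC=C(C)[C@H]2C)[C@H]1CO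
F9 | step 8 | (3R)-3-methyl-5-[(1S,2S)-1,2,3-trimethylcyclohex-3-en-1-yl]pentane-1,3-diol | O[C@](C)(CC[C@]1(C)CCC=C(C)[C@H]1C)CCO
F10 | step 8 | (3R)-3-hydroxy-3-methyl-5-[(1S,2S)-1,2,3-trimethylcyclohex-3-en-1-yl]pentanal | O[C@](C)(CC[C@]1(C)CCC=C(C)[C@H]1C)CC=O
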